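**Retrosynthetic overview**
1. Target 17 comes from the 7-endo type A bicyclic enol 16 by an oxidative radical cascade: C3–C11 closes the seven-membered (homoadamantane) bridge, then C12–C13 closes the cyclopentane; the isopropenyl group arises by oxidative elimination.
2. 16 comes from bicyclic dioxinone 12: the dioxinone is opened to an acylketene, trapped by prenol (C–O), and the prenyl group is moved to C3 by decarboxylative allylation.
3. 12 comes from carbinol 10 and hemiketal 9: the bicyclo[3.3.1] ring closes (C1–C8) by ionization at C8 and O9→C1 transfer.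
4. 9 comes from 5 + 7 by the key C–O ring closure: a dearomative Michael addition makes quaternary C5, and the O9–C8 hemiketal bond sets C7 trans to geranyl and holds C8 next to C1. O9 is the only free oxygen beside C5 because O4 is locked in the dioxinone.
5. 5 comes from catalog dioxinone 1 by acylation and geranylation. Ring order: arene (bought) → dihydropyran hemiketal → bicyclo[3.3.1]nonane → seven-membered bridge → cyclopentane.

Assumption: 1 is bought as a catalog compound (it is also one step from 2,4,6-trihydroxybenzoic acid, acetone and TFAA).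
Numbering used for 8–17: C1 carries isobutyryl; C2, C4, C9 are the oxygenated ring carbons (C9 between C1 and C5); C3 lies between C2 and C4; C5 carries geranyl; C6 (CH2), C7 (CH), C8 (CMe2 or C–O) form the second bridge; C10 is the CH2 on C7, C11 the next CH, C12 its CMe2, C13 the isopropenyl-bearing CH, C14 the CH2 on C3. In 1–5 (benzodioxinone numbering) C6 = C1, C8 = C5, C4a = C3, O1 = O4, 7-O = O9.

**Step 1**
Reactants: 1 5,7-dihydroxy-2,2-dimethyl-4H-1,3-benzodioxin-4-one; 2 isobutyryl chloride
Product: 3 5,7-dihydroxy-2,2-dimethyl-6-(2-methylpropanoyl)-4H-1,3-benzodioxin-4-one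
Conditions: TiCl4, (CH2Cl)2, 0 → 60 °C
Reagents that add atoms: none
Why: Friedel–Crafts C-acylation under Lewis-acid (Fries-reversible) conditions should favour C6, where the new ketone sits between two hydroxyls (double chelation) and avoids the acetal CMe2 next to C8; this regiochemistry is argued, not proven.

**Step 2**
Reactants: 3 the 6-isobutyryl benzodioxinone; 4 geranyl acetate
Product: 5 8-[(2E)-3,7-dimethylocta-2,6-dien-1-yl]-5,7-dihydroxy-2,2-dimethyl-6-(2-methylpropanoyl)-4H-1,3-benzodioxin-4-one
Conditions: Pd(PPh3)4 (5 mol%), Et3N, THF, 60 °C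
Reagents that add atoms: none
Why: Tsuji–Trost allylation with zerovalent palladium: O-geranylation of the acidic phenol is reversible and funnels to the only free ring carbon (C8), with attack at the CH2 terminus keeping the E-geranyl chain.

**Step 3**
Reactants: 6 6-methylhept-5-en-2-one (sulcatone)
Product: 7 6-methyl-3-methylidenehept-5-en-2-one
Conditions: (CH2O)n, i-Pr2NH·CF3CO2H, THF, 65 °C
Reagents that add atoms: formaldehyde (as paraformaldehyde), C=O
Why: Mannich-type α-methylenation at the more substituted α-carbon (thermodynamic enol) followed by amine elimination gives the α-substituted vinyl ketone.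

**Step 4**
Reactants: 5 the 8-geranyl benzodioxinone; 7 the enone
Product: 9 trans cyclic hemiketal (O9–C8 bond formed; C5 and C7 configured as in 16; anomer mixture), via open-chain Michael adduct 8 (not isolated)
Conditions: 7 (1.5 equiv), N-(9-anthracenylmethyl)cinchoninium or -cinchonidinium chloride (10 mol%, the pseudoenantiomer that delivers 9), Cs2CO3, PhMe–CH2Cl2, −40 °C; then pyrrolidinium acetate (20 mol%), CH2Cl2, 23 °C
Reagents that add atoms: none
Why: Proposed new method: the chiral ammonium pairs with the 7-oxido group (the only oxido beside the reacting carbon) and shields one face while that carbon adds to the vinyl ketone (dearomative Michael addition, quaternary C5); the δ-keto enol then closes through O9 to the six-membered hemiketal, and enamine-mediated epimerization of the ring-opened ketone puts the C7 prenyl equatorial, i.e. trans to the necessarily axial geranyl (1,3-diaxial avoidance); closest known reactions are the phase-transfer-catalysed enantioselective alkylative dearomatization of acylphloroglucinols with enals and the Michael addition/hemiketalization of 4-hydroxycoumarin with enones; the sense of induction must be found by experiment.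

**Step 5**
Reactants: 9 the cyclic hemiketal
Product: 10 ring-opened tertiary carbinol (C5 bears geranyl and CH2–CH(prenyl)–C(CH3)2OH)
Conditions: MeMgBr (4 equiv), CeCl3, THF, −78 → −20 °C
Reagents that add atoms: methylmagnesium bromide, C[Mg]Br
Why: Deprotonation opens the hemiketal to the methyl ketone, and cerium-assisted Grignard 1,2-addition outruns enolization (no C7 epimerization, no retro-Michael) and attack on the less electrophilic dioxinone carbonyl; C8 becomes CMe2 and is not stereogenic.

**Step 6**
Reactants: 10 the tertiary carbinol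
Product: 12 type A bicyclo[3.3.1]nonane dioxinone (1-isobutyryl; 5-geranyl; 7-endo-prenyl; 8,8-dimethyl), via O-cyclised dihydropyran 11 (not isolated)
Conditions: BF3·OEt2, CH2Cl2, −60 → −10 °C
Reagents that add atoms: none
Why: SN1 ionization gives the C8 cation, trapped reversibly at O9 and then passed to the adjacent C1 enol carbon (biomimetic cation–enol cyclization, net 1,3 O→C shift); C3 is the non-nucleophilic dioxinone α-carbon and O4 is an acetal oxygen, so only type A closure is productive, and the trans C5/C7 relationship places the C7 prenyl endo.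

**Step 7**
Reactants: 12 the bicyclic dioxinone; 13 prenol (3-methylbut-2-en-1-ol)
Product: 16 (1R,5R,7R)-5-geranyl-4-hydroxy-1-isobutyryl-8,8-dimethyl-3,7-diprenylbicyclo[3.3.1]non-3-ene-2,9-dione, via acylketene 14 (not isolated), via prenyl beta-keto ester 15 (not isolated)
Conditions: 13 (3 equiv), PhMe, 105 °C; then Pd(PPh3)4 (5 mol%), 45 °C
Reagents that add atoms: none
Why: Retro-hetero-Diels–Alder of the 1,3-dioxin-4-one releases acetone and an acylketene that prenol traps as the ester; zerovalent palladium then effects Tsuji decarboxylative allylation, the soft diketonate attacking the CH2 terminus to give the C3-prenyl enol.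

**Step 8**
Reactants: 16 the bicyclic enol
Product: 17 CNP0280463.1, (1S,3S,5R,7R,11S,13S)
Conditions: Mn(OAc)3·2H2O (2.2 equiv), Cu(OAc)2·H2O (1 equiv), AcOH, 23 °C
Reagents that add atoms: none
Why: Oxidative radical cyclization: trivalent manganese oxidizes the enol to the C3 radical, which adds 7-exo to the endo C7 prenyl (CMe2 terminus turned to the C4/C6 side, away from the C8 methyls, setting C11), then 5-exo to the C3 prenyl on the open face (setting C13), and divalent copper oxidizes the tertiary radical with β-hydride loss to the isopropenyl group; C3 is fixed by the cage.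

**Compound list**
1 | 5,7-dihydroxy-2,2-dimethyl-4H-1,3-benzodioxin-4-one | CC1(C)OC(=O)c2c(O)cc(O)cc2O1 | starting material
2 | isobutyryl chloride | CC(C)C(Cl)=O | starting material
3 | 5,7-dihydroxy-2,2-dimethyl-6-(2-methylpropanoyl)-4H-1,3-benzodioxin-4-one | CC(C)C(=O)c1c(O)cc2OC(C)(C)OC(=O)c2c1O | intermediate
4 | geranyl acetate, (2E)-3,7-dimethylocta-2,6-dien-1-yl acetate | CC(=O)OC/C=C(\C)CCC=C(C)C | starting material
5 | 8-geranyl-5,7-dihydroxy-2,2-dimethyl-6-(2-methylpropanoyl)-4H-1,3-benzodioxin-4-one | CC(C)C(=O)c1c(O)c(C/C=C(\C)CCC=C(C)C)c2OC(C)(C)OC(=O)c2c1O | intermediate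
6 | 6-methylhept-5-en-2-one | CC(=O)CCC=C(C)C | starting material
7 | 6-methyl-3-methylidenehept-5-en-2-one | CC(=O)C(=C)CC=C(C)C | intermediate
8 | open-chain Michael adduct: dearomatised dioxinone-dienone, C5 bearing geranyl and a 2-acetyl-5-methylhex-4-en-1-yl chain (C7 epimers; not isolated) | CC(C)C(=O)C1=C(O)C2=C(OC(C)(C)OC2=O)[C@@](C/C=C(\C)CCC=C(C)C)(CC(CC=C(C)C)C(C)=O)C1=O | intermediate
9 | cyclic hemiketal: O9 closed onto the side-chain ketone (2-hydroxy-2-methyl-3-prenyl-dihydropyran fused at C9–C5), C7 prenyl trans to C5 geranyl, anomer mixture | CC(C)C(=O)C1=C2OC(C)(O)[C@H](CC=C(C)C)C[C@]2(C/C=C(\C)CCC=C(C)C)C3=C(C1=O)C(=O)OC(C)(C)O3 | intermediate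
10 | tertiary carbinol: ring-opened dienone, C5 bearing geranyl and CH2–CH(prenyl)–C(CH3)2OH, dioxinone intact | CC(C)C(=O)C1=C(O)C2=C(OC(C)(C)OC2=O)[C@@](C/C=C(\C)CCC=C(C)C)(C[C@@H](CC=C(C)C)C(C)(C)O)C1=O | intermediate
11 | O-cyclised 2,2-dimethyl-3-prenyl-dihydropyran (O9–C8 bond; not isolated) | CC(C)C(=O)C1=C2OC(C)(C)[C@H](CC=C(C)C)C[C@]2(C/C=C(\C)CCC=C(C)C)C3=C(C1=O)C(=O)OC(C)(C)O3 | intermediate
12 | type A bicyclo[3.3.1]nonane-2,9-dione with the C3/C4 dioxinone: 1-isobutyryl, 5-geranyl, 7-endo-prenyl, 8,8-dimethyl (stereocentres as in 16) | CC1(C)OC(=O)C2=C(O1)[C@@]3(C/C=C(\C)CCC=C(C)C)C[C@@H](CC=C(C)C)C(C)(C)[C@](C(=O)C(C)C)(C3=O)C2=O | intermediate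
13 | prenol, 3-methylbut-2-en-1-ol | CC(C)=CCO | starting material
14 | acylketene (C3=C=O) of the bicyclic 2,4,9-trione (not isolated) | O=C=C1C(=O)[C@@]2(C/C=C(\C)CCC=C(C)C)C[C@@H](CC=C(C)C)C(C)(C)[C@](C(=O)C(C)C)(C2=O)C1=O | intermediate
15 | prenyl ester of the bicyclic 4-hydroxy-2,9-dioxo-3-ene-3-carboxylic acid (not isolated) | CC(C)=CCOC(=O)C1=C(O)[C@@]2(C/C=C(\C)CCC=C(C)C)C[C@@H](CC=C(C)C)C(C)(C)[C@](C(=O)C(C)C)(C2=O)C1=O | intermediate
16 | (1R,5R,7R)-5-[(2E)-3,7-dimethylocta-2,6-dien-1-yl]-4-hydroxy-8,8-dimethyl-3,7-bis(3-methylbut-2-en-1-yl)-1-(2-methylpropanoyl)bicyclo[3.3.1]non-3-ene-2,9-dione | CC(C)=CCC1=C(O)[C@@]2(C/C=C(\C)CCC=C(C)C)C[C@@H](CC=C(C)C)C(C)(C)[C@](C(=O)C(C)C)(C2=O)C1=O | intermediate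
17 | CNP0280463.1: (1S,3S,5R,7R,11S,13S) caged tetraketone; C3–C11 and C10–C7 form the homoadamantane bridge, C3/C14/C13/C12/C11 the cyclopentane, 13-isopropenyl, 12,12- and 8,8-dimethyl, 1-isobutyryl, 5-geranyl | C=C(C)[C@@H]1C[C@@]23C(=O)[C@@]4(C/C=C(\C)CCC=C(C)C)C[C@@H](C[C@H]2C1(C)C)C(C)(C)[C@](C(=O)C(C)C)(C4=O)C3=O | target

**Step count**
Total: 8 steps. Longest linear sequence: 7 steps (1, 2, 4, 5, 6, 7, 8; step 3 is the side branch).

**Three steps most likely to fail**

Step 4 (the proposed new step). Facial control of a nearly flat, remote nucleophile may be poor, and base could trigger retro-Michael erosion. Fallback with known chemistry: setting out from 5 (with 7), run the same Michael addition/hemiketalization with achiral base only (Cs2CO3, no chiral salt), equilibrate C7 as before, and separate the racemate (9 and its mirror image, ent-hemiketal F1) by preparative HPLC on a chiral stationary phase; the route is rejoined at 9.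

Step 6. The cation may stop at the O-cyclised pyran 11, lose a proton (epimerizing C7), or attack the geranyl chain. Fallback: setting out from 10, silylate both hydroxyls (TMSOTf, Et3N) to the bis(trimethylsilyl) compound F2 (C1=C2 silyl enol ether, tertiary silyl ether); then TiCl4 at −78 °C effects Lewis-acid tert-alkylation of the silyl enol ether at C1 under aprotic conditions; the route is rejoined at 12.

Step 8. The C3 radical may instead be oxidized to O-cyclised products or add to the geranyl chain. Fallback: setting out from 16, chlorinate C3 with N-chlorosuccinimide to the 3-chloro-3-prenyl-2,4-dione F3 (C3 epimers); run an atom-transfer radical cyclization with CuCl and tris(2-pyridylmethyl)amine (monovalent copper) to the cage tertiary chloride F4; eliminate HCl with DBU to the isopropenyl group; the route is rejoined at 17.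

**Further compounds**
F1 | step 4 | enantiomer of cyclic hemiketal 9 | CC(C)C(=O)C1=C2OC(C)(O)[C@@H](CC=C(C)C)C[C@@]2(C/C=C(\C)CCC=C(C)C)C3=C(C1=O)C(=O)OC(C)(C)O3
F2 | step 6 | bis(trimethylsilyl) derivative of 10 (O2 silyl enol ether and tertiary silyl ether) | CC(C)C(=O)C1=C(O[Si](C)(C)C)C2=C(OC(C)(C)OC2=O)[C@@](C/C=C(\C)CCC=C(C)C)(C[C@@H](CC=C(C)C)C(C)(C)O[Si](C)(C)C)C1=O
F3 | step 8 | 3-chloro-3-prenyl bicyclic 2,4,9-trione from 16 (C3 epimers) | CC(C)=CCC1(Cl)C(=O)[C@@]2(C/C=C(\C)CCC=C(C)C)C[C@@H](CC=C(C)C)C(C)(C)[C@](C(=O)C(C)C)(C2=O)C1=O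
F4 | step 8 | cage tertiary chloride: 17 with 2-chloropropan-2-yl in place of isopropenyl | CC(C)(Cl)[C@@H]1C[C@@]23C(=O)[C@@]4(C/C=C(\C)CCC=C(C)C)C[C@@H](C[C@H]2C1(C)C)C(C)(C)[C@](C(=O)C(C)C)(C4=O)C3=O
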